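## Analysis of the target

The target is a chroman-2,4-dione, a benzo ring fused through C4a and C8a to a pyran-2,4-dione ring. Its C3 is a quaternary carbon that carries a (2E,6E)-farnesyl group and a seventeen-carbon chain, C1'H2–C2'H2–C3'(=O)–C4'≡C5'–C6'≡C7'–C8'H(OH)–C9'H=C10'H–n-heptyl with a 9'Z olefin. There are two stereocentres, C3 (S) and the carbinol C8' (S). A rigid diynone rod of eight bonds separates them, so neither can direct the other and each has to be set by its own reagent control, alongside three olefin geometries. The sensitive groups are numerous: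

- the aryl lactone at C2, an activated ester of a non-enolisable β-keto acid that is opened irreversibly by hydroxide, alkoxide or amine nucleophiles;
- the diynone C3'–C7', a strong conjugate acceptor;
- the carbinol C8', which is both allylic and propargylic and ionises under acid;
- the Z-olefin, which isomerises whenever it is conjugated to a carbonyl group;
- the three trisubstituted farnesyl olefins, which cyclise under protic or strong Lewis acid;
- every terminal diyne on the way.

The difficulty is twofold. C3 lies between two carbonyl groups of similar size, so a catalyst must tell the lactone side from the ketone side. The polyyne must also be joined to an electrophile-rich, base-labile half without any strongly basic or nucleophilic reagent. The strategy rests on the ketone carbon C3'. Cutting the bond C3'–C4' divides the molecule into a C27 acyl half (ring system, farnesyl group, C3) and a C14 enediynol half (C8', Z-olefin). Each stereocentre is then made in a small fragment, and the diynone exists only for the last two steps.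

## Retrosynthetic reasoning

**22 to 21.** The last operation is removal of a silyl group from the C8' oxygen, so target 22 comes from its tert-butyldimethylsilyl ether 21. The carbinol is masked during the union because a free secondary alcohol would compete for the acylating agent. A silyl ether is chosen because it can be removed by a buffered fluoride source, which touches neither the lactone, the diynone nor the polyene.

**21 to 10 and 20.** The bond between the ketone carbon C3' and the alkyne carbon C4' is cut, giving acid chloride 10 and terminal diyne 20. This is the only cut that yields two halves of comparable size, each with one finished stereocentre. A cut between C5' and C6' would need a terminal ynone, which is too electrophilic to handle. A cut at C7'–C8' would require the carbinol to be set by adding a metallated diynone to an enal in the presence of the lactone. The forward reaction must acylate the terminal diyne carbon under conditions that are neither strongly basic nor nucleophilic; a palladium/copper-catalysed acylation with a tertiary amine meets this.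

**10 to 9 to 7.** The acid chloride 10 is traced to acid 9 and this to tert-butyl ester 7. The chlorination must release no mineral acid, because three trisubstituted olefins are present. The ester must be cleaved without hydroxide, because the lactone of 7 would open first. A tert-butyl ester, removed by silyl-triflate-induced loss of the tert-butyl group under amine buffering, satisfies both demands.

**7 to 4 and 6.** The bond from C3 to the farnesyl CH2 is cut, giving 3-substituted hydroxycoumarin 4 and farnesyl methyl carbonate 6. The farnesyl group is introduced last at C3 because an allylic carbonate can be ionised by zerovalent palladium inside a chiral ligand pocket. This makes the bond construction and the setting of C3 one event. Attack at the CH2 terminus of the allyl unit is required, and it is favoured because attack at the tertiary terminus would create two adjacent quaternary carbons.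

**6 to 5.** Carbonate 6 is the activated form of (2E,6E)-farnesol 5, which supplies both E-olefins ready-made.

**4 to 3 to 1 and 2.** In 4 the bond C3–C4 is cut (intramolecular Claisen condensation of aryl ester 3) and then the aryl ester C–O bond, leading to methyl salicylate 1 and glutaric half-ester 2. Attaching the three-carbon ester chain to a preformed, 3-unsubstituted enol-lactone by conjugate addition to an acrylic ester was considered. The acidity of that enol makes it a sluggish donor towards simple acrylates, and double addition competes. The chain is therefore built in during ring construction, where the regiochemistry is fixed by ring size.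

**20 to 19 to 18.** Terminal diyne 20 comes from C-silylated diyne 19 by selective cleavage of the alkynyl C–Si bond, and 19 from alcohol 18 by O-silylation. The two silicon groups differ enough in lability that the alkyne can be freed while the ether stays.

**18 to 13 and 16.** The bond between C8' and the alkyne carbon is cut, giving (Z)-enal 13 and silyl diyne 16. A catalytic enantioselective 1,2-addition of the diyne sets the carbinol, while the Z-olefin is already in place in the aldehyde.

**16 to 14, and 13 to 12 to 11.** Diyne 16 is obtained by removing one silyl group from the symmetrical bis-silyl diyne 14. Enal 13 comes from allylic alcohol 12 by mild oxidation, and 12 from alkynol 11 by syn semi-hydrogenation, which defines the Z geometry.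

## Alternatives that were turned down

**Alternative 1:** The pyran-2,4-dione ring is disconnected at O1–C8a and C4–C4a, so the benzo ring is attached last. In the forward sense the carboxylate of the enantiopure quaternary malonic half-ester A2 adds to an aryne released by fluoride from the silylaryl triflate A3. The resulting aryl anion acylates the neighbouring trifluoroethyl ester and closes the six-membered ring to give A1.
- In its favour: the quaternary centre is set in an acyclic malonate, where desymmetrisation methods are well developed, and C- versus O-alkylation of an ambident enolate never arises. On this point it is stronger than the chosen route.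
- Against it: the aryl anion can also attack the carbonyl of its own aryl ester through a four-membered transition state (the usual acyl-migration path of arynes with carboxylates). Lactonisation of that ketone on the trifluoroethyl ester then exchanges the roles of the two carbonyl carbons and gives the mirror image at C3, so the two pathways erode the enantiomeric purity. Simple protonation of the aryl anion is a further leak.
- Step economy: A1 carries the side chain at the alcohol oxidation level. Three more steps are needed to reach acid 9, and the union with 20 is still required.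
- In comparison, the chosen strategy offers a shorter path to 10 and a stereocentre that no competing pathway can invert once it is formed.

**Alternative 2:** The bond C3–C4 is formed by a 1,2-acyl shift. A strong Lewis acid opens the epoxy ketone A5 at its fully substituted carbon, the aroyl group migrates to that carbon with inversion, and the keto aldehyde A4 results. Oxidation of the aldehyde, removal of both silyl groups and lactonisation would then build the ring.
- In its favour: the transfer of configuration from epoxide to quaternary carbon is stereospecific. That is more dependable than any catalyst-controlled alkylation, and on this point the alternative is stronger.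
- Against it: the configuration of A5 depends on an enone whose β-carbon carries two CH2 substituents (farnesyl and silyloxypropyl) that are almost identical in size. The olefin geometry, and with it the stereocentre, is therefore hard to control. The Lewis acid also generates cationic character two atoms away from the first farnesyl olefin, which invites cation–olefin cyclisation.
- Step economy: the route to the acid is at least six steps longer than the chosen one.
- In comparison, the chosen strategy gives up stereospecificity. It gains a catalytic step whose ligand is available in both mirror-image forms, and a far shorter sequence.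

**Alternative 3:** The bond from C3 to the farnesyl CH2 is the key disconnection. Zerovalent palladium with a chiral diaminocyclohexane-derived bisphosphine ionises carbonate 6, and the enolate of the 3-(silyloxypropyl)hydroxycoumarin A7 attacks the CH2 terminus through C3 to give A6.
- In its favour: this is the same reaction type that the chosen route uses in step 4, so the two are equal on the setting of C3. The silyl ether of A6 is removed more gently than a tert-butyl ester beside a polyene, and a silyloxypropyl chain cannot interfere in the allylation. On these two points the alternative is as strong or stronger.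
- Against it: A6 is three steps (desilylation and two oxidations in the presence of the farnesyl olefins) away from acid 9. The plan also leaves the union with the C14 enediynol undefined.
- In comparison, the chosen strategy carries the carboxyl oxidation level from the first step. It places the effort on a convergent union that keeps the diynone out of every step but the last two.

Key step: step 13

Assumption: the sense of induction of the two chiral catalysts (steps 4 and 10) cannot be predicted with certainty for these substrates. The ligand antipodes written are those expected to give the drawn configurations, and the mirror-image ligand would be used if the opposite sense were found.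

## Route

Step 1
Reactants: 1 methyl salicylate; 2 5-tert-butoxy-5-oxopentanoic acid
Product: 3 methyl 2-[(5-tert-butoxy-5-oxopentanoyl)oxy]benzoate
Conditions: EDC·HCl, DMAP (cat.), CH2Cl2, 0 °C → rt
Reagents that add atoms: none
Why: Steglich esterification; the carbodiimide-activated free carboxyl of 2 acylates the phenol of 1 under DMAP catalysis, and neither existing ester is affected.

Step 2
Reactants: 3 methyl 2-[(5-tert-butoxy-5-oxopentanoyl)oxy]benzoate
Product: 4 tert-butyl 3-(4-hydroxy-2-oxo-2H-chromen-3-yl)propanoate
Conditions: LiN(SiMe3)2 (2.2 equiv), THF, −78 → 0 °C; then 1 M HCl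
Reagents that add atoms: none
Why: Intramolecular Claisen (Dieckmann-type) condensation, the classical entry to 3-alkyl-4-hydroxycoumarins; the aryl ester enolate attacks the neighbouring methyl ester in a six-membered closure and deprotonation of the acidic product drives it, whereas the tert-butyl ester enolate could only close a four- or eight-membered ring.

Step 3
Reactants: 5 (2E,6E)-farnesol
Product: 6 (2E,6E)-farnesyl methyl carbonate
Conditions: ClCO2Me, pyridine, CH2Cl2, 0 °C
Reagents that add atoms: methyl chloroformate, COC(=O)Cl
Why: O-acylation of a primary allylic alcohol with a chloroformate; the allylic C–O bond is not touched, so both olefin geometries are kept.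

Step 4
Reactants: 4 tert-butyl 3-(4-hydroxy-2-oxo-2H-chromen-3-yl)propanoate; 6 (2E,6E)-farnesyl methyl carbonate
Product: 7 tert-butyl 3-[(3S)-3-[(2E,6E)-farnesyl]-2,4-dioxochroman-3-yl]propanoate
Conditions: 4 (1.1 equiv), Pd2(dba)3·CHCl3 (2.5 mol %), (R,R)-DACH-phenyl Trost ligand (7.5 mol %), CH2Cl2, 0 °C → rt
Reagents that add atoms: none
Why: Asymmetric Tsuji–Trost allylic alkylation of a prochiral, stabilised cyclic β-dicarbonyl enolate, as known for 2-substituted β-keto esters and azlactones with 3,3-disubstituted allyl electrophiles. The methoxide released on ionisation of 6 deprotonates 4, and the enolate attacks the CH2 terminus of the farnesyl–palladium complex on the Si face of C3 (C2 > C4 > CH2) inside the ligand pocket, which gives the S centre. Any O-farnesyl enol ether is re-ionised by zerovalent palladium and funnelled to the C-alkylated product.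

Step 5
Reactants: 7 tert-butyl 3-[(3S)-3-[(2E,6E)-farnesyl]-2,4-dioxochroman-3-yl]propanoate
Product: 9 3-[(3S)-3-[(2E,6E)-farnesyl]-2,4-dioxochroman-3-yl]propanoic acid, via trimethylsilyl ester 8 (not isolated)
Conditions: TMSOTf (3 equiv), 2,6-lutidine (4 equiv), CH2Cl2, 0 °C; then pH 4 citrate buffer
Reagents that add atoms: none
Why: Silyl-triflate-mediated cleavage of a tert-butyl ester; O-silylation of the ester carbonyl and loss of the tert-butyl group as isobutene give the silyl ester, which hydrolyses on work-up. The amine buffer keeps free acid away from the farnesyl olefins, and no hydroxide ever meets the lactone; C3 has no alpha hydrogen and cannot epimerise.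

Step 6
Reactants: 9 3-[(3S)-3-[(2E,6E)-farnesyl]-2,4-dioxochroman-3-yl]propanoic acid
Product: 10 3-[(3S)-3-[(2E,6E)-farnesyl]-2,4-dioxochroman-3-yl]propanoyl chloride
Conditions: 1-chloro-N,N,2-trimethylprop-1-en-1-amine (1.2 equiv), CH2Cl2, 0 °C → rt; solution used directly
Reagents that add atoms: 1-chloro-N,N,2-trimethylprop-1-en-1-amine (Ghosez reagent), CC(C)=C(Cl)N(C)C
Why: Acid chloride formation with an α-chloroenamine under neutral conditions; the only by-product is an inert amide and no hydrogen chloride is released, so the trisubstituted olefins are not hydrochlorinated.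

Step 7
Reactants: 11 dec-2-yn-1-ol
Product: 12 (Z)-dec-2-en-1-ol
Conditions: H2 (1 atm), Pd/CaCO3 poisoned with Pb(OAc)2 (Lindlar catalyst), quinoline, EtOAc/hexane, rt
Reagents that add atoms: none
Why: Lindlar semi-hydrogenation; syn delivery of hydrogen on the poisoned palladium surface gives the Z-olefin and stops at the alkene stage.

Step 8
Reactants: 12 (Z)-dec-2-en-1-ol
Product: 13 (Z)-dec-2-enal
Conditions: Dess–Martin periodinane, NaHCO3, CH2Cl2, 0 °C; used crude at once
Reagents that add atoms: none
Why: Dess–Martin oxidation of a primary allylic alcohol under bicarbonate buffering; the neutral, cold conditions and immediate use of the aldehyde avoid Z to E isomerisation.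

Step 9
Reactants: 14 1,4-bis(trimethylsilyl)buta-1,3-diyne
Product: 16 buta-1,3-diyn-1-yl(trimethyl)silane, via lithium 4-(trimethylsilyl)buta-1,3-diyn-1-ide 15 (not isolated)
Conditions: MeLi·LiBr (1.05 equiv), Et2O, −78 °C → rt; then sat. aq. NH4Cl, 0 °C; kept as a toluene solution
Reagents that add atoms: none
Why: Mono-desilylation by attack of methyllithium at silicon; the lithium diynide formed is deactivated towards a second cleavage, and protonation gives the terminal diyne.

Step 10
Reactants: 13 (Z)-dec-2-enal; 16 buta-1,3-diyn-1-yl(trimethyl)silane
Product: 18 (5S,6Z)-1-(trimethylsilyl)tetradec-6-ene-1,3-diyn-5-ol, via methyl[4-(trimethylsilyl)buta-1,3-diyn-1-yl]zinc 17 (not isolated)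
Conditions: Me2Zn (3 equiv), (S,S)-ProPhenol (10 mol %), Ph3P=O (20 mol %), toluene, 0–4 °C; then aq. NH4Cl
Reagents that add atoms: none
Why: Zinc–ProPhenol-catalysed enantioselective 1,2-addition of a terminal 1,3-diyne to an α,β-unsaturated aldehyde; the dinuclear zinc complex binds the aldehyde and the zinc diynylide together and delivers the diynyl group to the Re face of the carbonyl, which gives the S carbinol. The Z-olefin is carried in from 13.

Step 11
Reactants: 18 (5S,6Z)-1-(trimethylsilyl)tetradec-6-ene-1,3-diyn-5-ol
Product: 19 tert-butyldimethyl{[(5S,6Z)-1-(trimethylsilyl)tetradec-6-ene-1,3-diyn-5-yl]oxy}silane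
Conditions: TBSCl, imidazole, DMF, 0 °C → rt
Reagents that add atoms: tert-butyldimethylsilyl chloride, CC(C)(C)[Si](C)(C)Cl
Why: Standard silylation of a secondary alcohol with imidazole catalysis; the C–O bond of the carbinol is not involved, so its configuration is kept.

Step 12
Reactants: 19 tert-butyldimethyl{[(5S,6Z)-1-(trimethylsilyl)tetradec-6-ene-1,3-diyn-5-yl]oxy}silane
Product: 20 tert-butyldimethyl{[(5S,6Z)-tetradec-6-ene-1,3-diyn-5-yl]oxy}silane
Conditions: K2CO3 (0.3 equiv), MeOH/THF, 0 °C; used at once as a THF solution
Reagents that add atoms: none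
Why: Methanolysis of an alkynyl C–Si bond with catalytic carbonate; the hindered secondary silyl ether is stable to these conditions.

Step 13
Reactants: 10 3-[(3S)-3-[(2E,6E)-farnesyl]-2,4-dioxochroman-3-yl]propanoyl chloride; 20 tert-butyldimethyl{[(5S,6Z)-tetradec-6-ene-1,3-diyn-5-yl]oxy}silane
Product: 21 (3S)-3-[(8S,9Z)-8-(tert-butyldimethylsilyloxy)-3-oxoheptadec-9-ene-4,6-diyn-1-yl]-3-[(2E,6E)-farnesyl]chroman-2,4-dione
Conditions: PdCl2(PPh3)2 (3 mol %), CuI (6 mol %), NEt3 (1.5 equiv, added slowly), degassed THF, 0 °C → rt, argon
Reagents that add atoms: none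
Why: Acyl Sonogashira coupling: PdCl2(PPh3)2 is reduced in the flask to zerovalent palladium, which inserts into the C–Cl bond of 10; CuI and NEt3 convert the terminal C–H of 20 into a copper diynylide, which transmetallates, and reductive elimination forms the bond between the ketone carbon and C1 of the diyne. The closest known reaction type is the palladium/copper-catalysed coupling of aliphatic acid chlorides with terminal alkynes and terminal 1,3-diynes to give ynones. No ring is closed and no stereocentre is formed. C3 has no alpha hydrogen and the carbinol is held as its silyl ether, so both centres pass through unchanged. The step needs chemoselectivity for the acyl chloride over the aryl lactone and the C4 ketone, which is secured because only the C–Cl bond undergoes oxidative addition and the soft copper diynylide does not add to carbonyl groups. It also needs C-acylation to outrun ketene formation at the CH2 next to the acid chloride, which slow addition of a small excess of NEt3 at 0 °C favours. Rigorous degassing suppresses oxidative dimerisation of 20, and the absence of primary or secondary amines protects the diynone and the lactone from addition.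

Step 14
Reactants: 21 (3S)-3-[(8S,9Z)-8-(tert-butyldimethylsilyloxy)-3-oxoheptadec-9-ene-4,6-diyn-1-yl]-3-[(2E,6E)-farnesyl]chroman-2,4-dione
Product: 22 (3S)-3-[(8S,9Z)-8-hydroxy-3-oxoheptadec-9-ene-4,6-diyn-1-yl]-3-[(2E,6E)-farnesyl]chroman-2,4-dione
Conditions: HF·pyridine, pyridine, THF, 0 °C → rt
Reagents that add atoms: none
Why: Fluoride-induced Si–O cleavage in a pyridine-buffered medium; the conditions are neither basic enough to open the lactone nor acidic enough to ionise the allylic-propargylic carbinol or to protonate the farnesyl olefins.

## Compound list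

1 | methyl salicylate | COC(=O)c1ccccc1O | starting material
2 | 5-tert-butoxy-5-oxopentanoic acid | CC(C)(C)OC(=O)CCCC(=O)O | starting material
3 | methyl 2-[(5-tert-butoxy-5-oxopentanoyl)oxy]benzoate | COC(=O)c1ccccc1OC(=O)CCCC(=O)OC(C)(C)C | intermediate
4 | tert-butyl 3-(4-hydroxy-2-oxo-2H-chromen-3-yl)propanoate | CC(C)(C)OC(=O)CCC1=C(O)c2ccccc2OC1=O | intermediate
5 | (2E,6E)-farnesol | OC/C=C(\C)CC/C=C(\C)CCC=C(C)C | starting material
6 | (2E,6E)-farnesyl methyl carbonate | COC(=O)OC/C=C(\C)CC/C=C(\C)CCC=C(C)C | intermediate
7 | tert-butyl 3-[(3S)-3-[(2E,6E)-farnesyl]-2,4-dioxochroman-3-yl]propanoate | CC(C)(C)OC(=O)CC[C@@]1(C/C=C(\C)CC/C=C(\C)CCC=C(C)C)C(=O)Oc2ccccc2C1=O | intermediate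
8 | trimethylsilyl 3-[(3S)-3-[(2E,6E)-farnesyl]-2,4-dioxochroman-3-yl]propanoate | C[Si](C)(C)OC(=O)CC[C@@]1(C/C=C(\C)CC/C=C(\C)CCC=C(C)C)C(=O)Oc2ccccc2C1=O | intermediate
9 | 3-[(3S)-3-[(2E,6E)-farnesyl]-2,4-dioxochroman-3-yl]propanoic acid | OC(=O)CC[C@@]1(C/C=C(\C)CC/C=C(\C)CCC=C(C)C)C(=O)Oc2ccccc2C1=O | intermediate
10 | 3-[(3S)-3-[(2E,6E)-farnesyl]-2,4-dioxochroman-3-yl]propanoyl chloride | ClC(=O)CC[C@@]1(C/C=C(\C)CC/C=C(\C)CCC=C(C)C)C(=O)Oc2ccccc2C1=O | intermediate
11 | dec-2-yn-1-ol | CCCCCCCC#CCO | starting material
12 | (Z)-dec-2-en-1-ol | CCCCCCC/C=C\CO | intermediate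
13 | (Z)-dec-2-enal | CCCCCCC/C=C\C=O | intermediate
14 | 1,4-bis(trimethylsilyl)buta-1,3-diyne | C[Si](C)(C)C#CC#C[Si](C)(C)C | starting material
15 | lithium 4-(trimethylsilyl)buta-1,3-diyn-1-ide | [Li]C#CC#C[Si](C)(C)C | intermediate
16 | buta-1,3-diyn-1-yl(trimethyl)silane | C#CC#C[Si](C)(C)C | intermediate
17 | methyl[4-(trimethylsilyl)buta-1,3-diyn-1-yl]zinc | C[Zn]C#CC#C[Si](C)(C)C | intermediate
18 | (5S,6Z)-1-(trimethylsilyl)tetradec-6-ene-1,3-diyn-5-ol | CCCCCCC/C=C\[C@H](O)C#CC#C[Si](C)(C)C | intermediate
19 | tert-butyldimethyl{[(5S,6Z)-1-(trimethylsilyl)tetradec-6-ene-1,3-diyn-5-yl]oxy}silane | CCCCCCC/C=C\[C@H](O[Si](C)(C)C(C)(C)C)C#CC#C[Si](C)(C)C | intermediate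
20 | tert-butyldimethyl{[(5S,6Z)-tetradec-6-ene-1,3-diyn-5-yl]oxy}silane | CCCCCCC/C=C\[C@H](O[Si](C)(C)C(C)(C)C)C#CC#C | intermediate
21 | (3S)-3-[(8S,9Z)-8-(tert-butyldimethylsilyloxy)-3-oxoheptadec-9-ene-4,6-diyn-1-yl]-3-[(2E,6E)-farnesyl]chroman-2,4-dione | CCCCCCC/C=C\[C@H](O[Si](C)(C)C(C)(C)C)C#CC#CC(=O)CC[C@@]1(C/C=C(\C)CC/C=C(\C)CCC=C(C)C)C(=O)Oc2ccccc2C1=O | intermediate
22 | (3S)-3-[(8S,9Z)-8-hydroxy-3-oxoheptadec-9-ene-4,6-diyn-1-yl]-3-[(2E,6E)-farnesyl]chroman-2,4-dione | CCCCCCC/C=C\[C@H](O)C#CC#CC(=O)CC[C@@]1(C/C=C(\C)CC/C=C(\C)CCC=C(C)C)C(=O)Oc2ccccc2C1=O | target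

## Step count and least certain steps

Total step count: 14. Longest linear sequence: 7 steps (steps 1, 2, 4, 5, 6, 13, 14 from methyl salicylate 1; the diyne branch, steps 7, 8, 10, 11, 12, 13, 14 from 11, is of the same length).

**Step 13 (key step).**
- Risk: NEt3 may deprotonate the CH2 next to the acid chloride and divert it into ketene oligomerisation. The terminal diyne may dimerise oxidatively or polymerise before it is acylated. The acid chloride may rest partly as a cyclic pseudo-chloride formed with the C4 ketone, which slows oxidative addition. Chloride or amine may add to the diynone once it is formed.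
- Fallback: it keeps the same bond formation but removes base and copper. Diyne 20 is deprotonated with LiN(SiMe3)2 in THF at −78 °C and quenched with Bu3SnCl to give tributyl[(5S,6Z)-5-(tert-butyldimethylsilyloxy)tetradec-6-ene-1,3-diyn-1-yl]stannane F1. F1 is coupled with acid chloride 10 in a Stille acylation (PdCl2(PPh3)2, THF, rt to 50 °C, no amine) and returns to the route at 21.

**Step 4.**
- Risk: facial discrimination of the enolate may be poor. The new stereocentre lies on the nucleophile, outside the chiral pocket, and between two carbonyl groups that differ only in their distant neighbours. Slow capture of the allyl complex could also allow the 2,3-olefin of the farnesyl unit to lose its E geometry.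
- Fallback: induction is replaced by separation. Compounds 4 and 6 are coupled with achiral Pd(PPh3)4 in THF to give racemic tert-butyl 3-[3-[(2E,6E)-farnesyl]-2,4-dioxochroman-3-yl]propanoate F2. F2 is resolved by preparative supercritical fluid chromatography on a chiral stationary phase. The S enantiomer is 7, where the route is rejoined, and the R enantiomer, tert-butyl 3-[(3R)-3-[(2E,6E)-farnesyl]-2,4-dioxochroman-3-yl]propanoate F3, is set aside.

**Step 10.**
- Risk: the Z-enal may isomerise to the E-enal under the Lewis-acidic, amine-containing conditions before addition occurs. The enantioselectivity may also be insufficient for a Z-configured enal.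
- Fallback: lithium diynide 15, made from 14, is added to enal 13 in THF at −78 °C, where isomerisation is not expected. This gives racemic (Z)-1-(trimethylsilyl)tetradec-6-ene-1,3-diyn-5-ol F4. Lipase-catalysed acetylation (Burkholderia cepacia lipase, vinyl acetate, hexane) should then acylate the S enantiomer, as the empirical size rule for secondary alcohols predicts with the Z-alkenyl group as the larger substituent. The products are (5S,6Z)-1-(trimethylsilyl)tetradec-6-ene-1,3-diyn-5-yl acetate F5 and unreacted (5R,6Z)-1-(trimethylsilyl)tetradec-6-ene-1,3-diyn-5-ol F6. F6 can be converted into F5 by Mitsunobu inversion with acetic acid. K2CO3 in MeOH removes the acetate and the C-silyl group of F5 together to give (5S,6Z)-tetradec-6-ene-1,3-diyn-5-ol F7, and TBSCl/imidazole returns to the route at 20.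

**Step 5.**
- Risk: traces of triflic acid, or the tert-butyl cation, may start cationic cyclisation or double-bond migration in the farnesyl chain. Cleavage may also stall at partial conversion.
- Fallback: a fluoride-labile ester is carried from the start.
  - Glutaric anhydride is opened with 2-(trimethylsilyl)ethanol (DMAP) to give 5-oxo-5-[2-(trimethylsilyl)ethoxy]pentanoic acid F8.
  - F8 is esterified with 1 as in step 1 to give methyl 2-({5-oxo-5-[2-(trimethylsilyl)ethoxy]pentanoyl}oxy)benzoate F9.
  - Cyclisation as in step 2 gives 2-(trimethylsilyl)ethyl 3-(4-hydroxy-2-oxo-2H-chromen-3-yl)propanoate F10.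
  - Farnesylation with 6 as in step 4 gives 2-(trimethylsilyl)ethyl 3-[(3S)-3-[(2E,6E)-farnesyl]-2,4-dioxochroman-3-yl]propanoate F11.
  - Anhydrous fluoride (tris(dimethylamino)sulfonium difluorotrimethylsilicate, DMF, 0 °C, acidic buffer work-up) fragments the ester and returns to the route at 9.

**Step 14.**
- Risk: the secondary tert-butyldimethylsilyl ether may need long exposure. During that time the allylic-propargylic carbinol could ionise, or the diynone could take up fluoride or pyridine.
- Fallback: a more labile silyl group is used from 18 on.
  - Et3SiCl/imidazole gives triethyl{[(5S,6Z)-1-(trimethylsilyl)tetradec-6-ene-1,3-diyn-5-yl]oxy}silane F12.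
  - K2CO3/MeOH gives triethyl{[(5S,6Z)-tetradec-6-ene-1,3-diyn-5-yl]oxy}silane F13.
  - Coupling with 10 as in step 13 gives (3S)-3-[(8S,9Z)-3-oxo-8-(triethylsilyloxy)heptadec-9-ene-4,6-diyn-1-yl]-3-[(2E,6E)-farnesyl]chroman-2,4-dione F14.
  - AcOH/THF/H2O at rt removes the silyl group and returns to the route at 22.

## Further compounds

F1 | step 13 | tributyl[(5S,6Z)-5-(tert-butyldimethylsilyloxy)tetradec-6-ene-1,3-diyn-1-yl]stannane | CCCCCCC/C=C\[C@H](O[Si](C)(C)C(C)(C)C)C#CC#C[Sn](CCCC)(CCCC)CCCC
F2 | step 4 | racemic tert-butyl 3-[3-[(2E,6E)-farnesyl]-2,4-dioxochroman-3-yl]propanoate | CC(C)(C)OC(=O)CCC1(C/C=C(\C)CC/C=C(\C)CCC=C(C)C)C(=O)Oc2ccccc2C1=O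
F3 | step 4 | tert-butyl 3-[(3R)-3-[(2E,6E)-farnesyl]-2,4-dioxochroman-3-yl]propanoate | CC(C)(C)OC(=O)CC[C@]1(C/C=C(\C)CC/C=C(\C)CCC=C(C)C)C(=O)Oc2ccccc2C1=O
F4 | step 10 | racemic (Z)-1-(trimethylsilyl)tetradec-6-ene-1,3-diyn-5-ol | CCCCCCC/C=C\C(O)C#CC#C[Si](C)(C)C
F5 | step 10 | (5S,6Z)-1-(trimethylsilyl)tetradec-6-ene-1,3-diyn-5-yl acetate | CCCCCCC/C=C\[C@H](OC(C)=O)C#CC#C[Si](C)(C)C
F6 | step 10 | (5R,6Z)-1-(trimethylsilyl)tetradec-6-ene-1,3-diyn-5-ol | CCCCCCC/C=C\[C@@H](O)C#CC#C[Si](C)(C)C
F7 | step 10 | (5S,6Z)-tetradec-6-ene-1,3-diyn-5-ol | CCCCCCC/C=C\[C@H](O)C#CC#C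
F8 | step 5 | 5-oxo-5-[2-(trimethylsilyl)ethoxy]pentanoic acid | C[Si](C)(C)CCOC(=O)CCCC(=O)O
F9 | step 5 | methyl 2-({5-oxo-5-[2-(trimethylsilyl)ethoxy]pentanoyl}oxy)benzoate | COC(=O)c1ccccc1OC(=O)CCCC(=O)OCC[Si](C)(C)C
F10 | step 5 | 2-(trimethylsilyl)ethyl 3-(4-hydroxy-2-oxo-2H-chromen-3-yl)propanoate | C[Si](C)(C)CCOC(=O)CCC1=C(O)c2ccccc2OC1=O
F11 | step 5 | 2-(trimethylsilyl)ethyl 3-[(3S)-3-[(2E,6E)-farnesyl]-2,4-dioxochroman-3-yl]propanoate | C[Si](C)(C)CCOC(=O)CC[C@@]1(C/C=C(\C)CC/C=C(\C)CCC=C(C)C)C(=O)Oc2ccccc2C1=O
F12 | step 14 | triethyl{[(5S,6Z)-1-(trimethylsilyl)tetradec-6-ene-1,3-diyn-5-yl]oxy}silane | CCCCCCC/C=C\[C@H](O[Si](CC)(CC)CC)C#CC#C[Si](C)(C)C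
F13 | step 14 | triethyl{[(5S,6Z)-tetradec-6-ene-1,3-diyn-5-yl]oxy}silane | CCCCCCC/C=C\[C@H](O[Si](CC)(CC)CC)C#CC#C
F14 | step 14 | (3S)-3-[(8S,9Z)-3-oxo-8-(triethylsilyloxy)heptadec-9-ene-4,6-diyn-1-yl]-3-[(2E,6E)-farnesyl]chroman-2,4-dione | CCCCCCC/C=C\[C@H](O[Si](CC)(CC)CC)C#CC#CC(=O)CC[C@@]1(C/C=C(\C)CC/C=C(\C)CCC=C(C)C)C(=O)Oc2ccccc2C1=O
A1 | alternative 1 | (3S)-3-[3-(tert-butyldiphenylsilyloxy)propyl]-3-[(2E,6E)-farnesyl]chroman-2,4-dione | CC(C)(C)[Si](c1ccccc1)(c1ccccc1)OCCC[C@@]1(C/C=C(\C)CC/C=C(\C)CCC=C(C)C)C(=O)Oc2ccccc2C1=O
A2 | alternative 1 | (2R)-2-[3-(tert-butyldiphenylsilyloxy)propyl]-2-[(2E,6E)-farnesyl]malonic acid mono(2,2,2-trifluoroethyl) ester | CC(C)(C)[Si](c1ccccc1)(c1ccccc1)OCCC[C@@](C(=O)OCC(F)(F)F)(C/C=C(\C)CC/C=C(\C)CCC=C(C)C)C(=O)O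
A3 | alternative 1 | 2-(trimethylsilyl)phenyl trifluoromethanesulfonate | C[Si](C)(C)c1ccccc1OS(=O)(=O)C(F)(F)F
A4 | alternative 2 | (2R)-2-[3-(tert-butyldimethylsilyloxy)propyl]-3-[2-(tert-butyldimethylsilyloxy)phenyl]-2-[(2E,6E)-farnesyl]-3-oxopropanal | CC(C)(C)[Si](C)(C)OCCC[C@@](C(=O)c1ccccc1O[Si](C)(C)C(C)(C)C)(C/C=C(\C)CC/C=C(\C)CCC=C(C)C)C=O
A5 | alternative 2 | [(2R,3S)-3-[3-(tert-butyldimethylsilyloxy)propyl]-3-[(2E,6E)-farnesyl]oxiran-2-yl][2-(tert-butyldimethylsilyloxy)phenyl]methanone | CC(C)(C)[Si](C)(C)OCCC[C@@]1(C/C=C(\C)CC/C=C(\C)CCC=C(C)C)O[C@H]1C(=O)c1ccccc1O[Si](C)(C)C(C)(C)C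
A6 | alternative 3 | (3S)-3-[3-(tert-butyldimethylsilyloxy)propyl]-3-[(2E,6E)-farnesyl]chroman-2,4-dione | CC(C)(C)[Si](C)(C)OCCC[C@@]1(C/C=C(\C)CC/C=C(\C)CCC=C(C)C)C(=O)Oc2ccccc2C1=O
A7 | alternative 3 | 3-[3-(tert-butyldimethylsilyloxy)propyl]-4-hydroxy-2H-chromen-2-one | CC(C)(C)[Si](C)(C)OCCCC1=C(O)c2ccccc2OC1=O
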